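**Retrosynthetic overview** (side chain numbered C1′ benzylic to C15′ carbinol)
1. Target ⇐ aryl O‑TBS removal ⇐ C5′ acetylation ⇐ TES removal from the fully silylated skeleton.
2. Key late union: C7′–C8′ sp²–sp³ Negishi coupling of a western (E)-vinyl iodide (arene + C1′–C7′) with an eastern alkylzinc (C8′–C15′ silyloxy enone).
3. West: Ar–C1′ by Cu-catalysed aryl Grignard allylation; C2′=C3′ by Zr-catalysed carboalumination; C7′–I by hydrozirconation–iodination; C5′ by catalytic asymmetric propargylation of but-2-ynal.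
4. East: C12′–C13′ by vinyllithium/Weinreb ketone synthesis; C11′ from (S)-Roche ester through a zinc homoenolate vinylation (C9′–C10′).
5. No ring is built; the only ring (the arene) is carried from o-cresol.

Assumption: small commercial carbon donors (Me3Al, paraformaldehyde, allenylboronic acid pinacol ester, vinyl bromide, Ac2O) are treated as reagents and listed under "Reagents that add atoms"; (S)-TRIP is assumed to show the same facial preference with but-2-ynal as with aryl aldehydes.

**Route**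

Step 1
Reactants: 1 o-cresol
Product: 2 2,4-dibromo-6-methylphenol
Conditions: Br2 (2.1 equiv), AcOH, 15 °C → rt
Reagents that add atoms: bromine, BrBr
Why: Electrophilic aromatic bromination, the OH group directing both bromines to its free ortho and para positions.

Step 2
Reactants: 2 2,4-dibromo-6-methylphenol
Product: 3 2-bromo-6-methyl-1,4-benzoquinone
Conditions: CrO3, AcOH/H2O, 60 °C
Reagents that add atoms: chromium trioxide, O=[Cr](=O)=O
Why: Chromic acid oxidation of a 4-bromophenol to the p-quinone with oxidative loss of the para bromine, which fixes the 2-bromo-6-methyl pattern.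

Step 3
Reactants: 3 2-bromo-6-methyl-1,4-benzoquinone
Product: 4 2-bromo-6-methylbenzene-1,4-diol
Conditions: Na2S2O4, EtOAc/H2O, rt
Reagents that add atoms: none
Why: Dithionite reduction of a quinone to its hydroquinone.

Step 4
Reactants: 4 2-bromo-6-methylbenzene-1,4-diol
Product: 5 1-bromo-2,5-bis(tert-butyldimethylsilyloxy)-3-methylbenzene
Conditions: TBSCl, imidazole, DMAP (cat.), DMF, 50 °C
Reagents that add atoms: tert-butyldimethylsilyl chloride, CC(C)(C)[Si](C)(C)Cl
Why: Silyl ether protection of both phenols, giving acid-stable and fluoride-labile ethers that tolerate the organometallic steps.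

Step 5
Reactants: 6 but-2-yn-1-ol
Product: 7 but-2-ynal
Conditions: activated MnO2, CH2Cl2, rt; filter, use as solution
Reagents that add atoms: none
Why: MnO2 oxidation of a propargylic alcohol stops at the ynal.

Step 6
Reactants: 7 but-2-ynal
Product: 8 (S)-hepta-1,5-diyn-4-ol
Conditions: allenyl-Bpin (1.5 equiv), (S)-TRIP (10 mol %), 4 Å MS, toluene, −20 → 0 °C; aqueous work-up
Reagents that add atoms: allenylboronic acid pinacol ester, C=C=CB1OC(C)(C)C(C)(C)O1
Why: Chiral phosphoric acid-catalysed propargylation through a closed six-membered SE2′ transition state, the (S)-catalyst delivering the allenylboronate to the Si face of the aldehyde to set C5′ as S.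

Step 7
Reactants: 8 (S)-hepta-1,5-diyn-4-ol
Product: 9 (S)-4-(triethylsilyloxy)hepta-1,5-diyne
Conditions: TESCl, imidazole, CH2Cl2, 0 °C → rt
Reagents that add atoms: chlorotriethylsilane, CC[Si](CC)(CC)Cl
Why: Silyl protection of the carbinol as an acid-labile TES ether that is orthogonal to the aryl TBS ethers.

Step 8
Reactants: 9 (S)-4-(triethylsilyloxy)hepta-1,5-diyne
Product: 12 (2E,5S)-3-methyl-5-(triethylsilyloxy)oct-2-en-6-yn-1-ol, via alkenylalane 10 (not isolated), via lithium alkenylalanate 11 (not isolated)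
Conditions: AlMe3 (3 equiv), Cp2ZrCl2 (25 mol %), CH2Cl2, 0 °C → rt; strip volatiles; n-BuLi, THF/hexane, −78 °C; (CH2O)n, −78 °C → rt; Rochelle salt
Reagents that add atoms: trimethylaluminium, C[Al](C)C; paraformaldehyde (formaldehyde), C=O
Why: Negishi Zr-catalysed carboalumination adds Me and Al syn to the terminal alkyne only (the internal alkyne is far slower), and the alanate is hydroxymethylated with retention to give the 2′E allylic alcohol.

Step 9
Reactants: 12 (2E,5S)-3-methyl-5-(triethylsilyloxy)oct-2-en-6-yn-1-ol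
Product: 13 (2E,5S)-1-bromo-3-methyl-5-(triethylsilyloxy)oct-2-en-6-yne
Conditions: CBr4, PPh3, CH2Cl2, 0 °C
Reagents that add atoms: carbon tetrabromide, BrC(Br)(Br)Br
Why: Appel bromination of the primary allylic alcohol by SN2 without allylic shift or loss of the E geometry.

Step 10
Reactants: 5 1-bromo-2,5-bis(tert-butyldimethylsilyloxy)-3-methylbenzene; 13 (2E,5S)-1-bromo-3-methyl-5-(triethylsilyloxy)oct-2-en-6-yne
Product: 15 1,4-bis(tert-butyldimethylsilyloxy)-2-methyl-6-[(2E,5S)-3-methyl-5-(triethylsilyloxy)oct-2-en-6-yn-1-yl]benzene, via aryl Grignard reagent 14 (not isolated)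
Conditions: 5, Mg, THF, 50 °C; then 13, Li2CuCl4 (5 mol %), THF, −30 → 0 °C
Reagents that add atoms: none
Why: Kochi-type Cu-catalysed coupling of an aryl Grignard reagent with a primary, γ,γ-disubstituted allylic bromide proceeds by α (SN2) attack with retention of the E alkene.

Step 11
Reactants: 15 1,4-bis(tert-butyldimethylsilyloxy)-2-methyl-6-[(2E,5S)-3-methyl-5-(triethylsilyloxy)oct-2-en-6-yn-1-yl]benzene
Product: 17 1,4-bis(tert-butyldimethylsilyloxy)-2-[(2E,5S,6E)-7-iodo-3-methyl-5-(triethylsilyloxy)octa-2,6-dien-1-yl]-6-methylbenzene, via alkenylzirconocene 16 (not isolated)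
Conditions: Cp2Zr(H)Cl (2.5 equiv), THF, 45 °C; then I2, THF, 0 °C
Reagents that add atoms: iodine, II
Why: Schwartz hydrozirconation adds H–Zr syn with Zr on the less hindered methyl-bearing alkyne carbon, and iodinolysis with retention gives the (E)-vinyl iodide that fixes the 6′E geometry.

Step 12
Reactants: 18 2-methylbut-3-yn-2-ol
Product: 19 triethyl[(2-methylbut-3-yn-2-yl)oxy]silane
Conditions: TESCl, imidazole, DMAP (cat.), DMF, rt
Reagents that add atoms: chlorotriethylsilane, CC[Si](CC)(CC)Cl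
Why: Silyl protection of the tertiary alcohol so that the later vinyllithium is not quenched.

Step 13
Reactants: 19 triethyl[(2-methylbut-3-yn-2-yl)oxy]silane
Product: 21 (E)-triethyl[(4-iodo-2-methylbut-3-en-2-yl)oxy]silane, via alkenylzirconocene 20 (not isolated)
Conditions: Cp2Zr(H)Cl, THF, rt; then I2, 0 °C
Reagents that add atoms: iodine, II
Why: Hydrozirconation–iodination of a terminal alkyne (syn addition, Zr terminal) gives the (E)-1-iodoalkene that becomes C13′=C14′.

Step 14
Reactants: 22 methyl (S)-3-hydroxy-2-methylpropanoate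
Product: 23 methyl (R)-3-iodo-2-methylpropanoate
Conditions: I2, PPh3, imidazole, CH2Cl2, 0 °C → rt
Reagents that add atoms: iodine, II
Why: Garegg–Samuelsson (Appel-type) iodination of the primary alcohol, leaving the chiral-pool stereocentre (future C11′) untouched; the descriptor changes only through CIP priority.

Step 15
Reactants: 23 methyl (R)-3-iodo-2-methylpropanoate
Product: 25 methyl (S)-2-methylpent-4-enoate, via zinc homoenolate 24 (not isolated)
Conditions: activated Zn dust, DMA, 35 °C; then vinyl bromide (1 M in THF), Pd(PPh3)4 (3 mol %), rt → 40 °C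
Reagents that add atoms: vinyl bromide, C=CBr
Why: Zinc insertion gives a configurationally stable β-zincio ester that undergoes Negishi coupling with the vinyl halide without touching the stereocentre.

Step 16
Reactants: 25 methyl (S)-2-methylpent-4-enoate
Product: 26 (S)-N-methoxy-N,2-dimethylpent-4-enamide
Conditions: MeNHOMe·HCl, i-PrMgCl, THF, −20 → 0 °C
Reagents that add atoms: N,O-dimethylhydroxylamine hydrochloride, CNOC.Cl
Why: Weinreb amide formation by aminolysis of the ester with the magnesium amide at low temperature, which avoids α-epimerisation.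

Step 17
Reactants: 26 (S)-N-methoxy-N,2-dimethylpent-4-enamide
Product: 28 (S)-5-hydroxy-N-methoxy-N,2-dimethylpentanamide, via B-alkyl-9-BBN 27 (not isolated)
Conditions: 9-BBN, THF, 0 °C → rt; then aq NaOH, 30 % H2O2, 0 °C
Reagents that add atoms: hydrogen peroxide, OO
Why: Brown anti-Markovnikov hydroboration–oxidation of the terminal alkene, which 9-BBN attacks much faster than the Weinreb amide.

Step 18
Reactants: 28 (S)-5-hydroxy-N-methoxy-N,2-dimethylpentanamide
Product: 29 (S)-5-chloro-N-methoxy-N,2-dimethylpentanamide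
Conditions: PPh3, NCS, CH2Cl2, 0 °C → rt
Reagents that add atoms: N-chlorosuccinimide, O=C1CCC(=O)N1Cl
Why: Appel-type chlorination gives a primary chloride that is inert to the organolithium of the next step and is a latent iodide.

Step 19
Reactants: 21 (E)-triethyl[(4-iodo-2-methylbut-3-en-2-yl)oxy]silane; 29 (S)-5-chloro-N-methoxy-N,2-dimethylpentanamide
Product: 31 (3E,6S)-9-chloro-2,6-dimethyl-2-(triethylsilyloxy)non-3-en-5-one, via vinyllithium 30 (not isolated)
Conditions: 21, t-BuLi (2 equiv), Et2O, −78 °C; then 29, −78 → −40 °C; aq NH4Cl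
Reagents that add atoms: none
Why: Iodine–lithium exchange with retention of the E geometry followed by Weinreb ketone synthesis, in which the chelated tetrahedral intermediate prevents over-addition and the low temperature preserves C11′.

Step 20
Reactants: 31 (3E,6S)-9-chloro-2,6-dimethyl-2-(triethylsilyloxy)non-3-en-5-one
Product: 32 (3E,6S)-9-iodo-2,6-dimethyl-2-(triethylsilyloxy)non-3-en-5-one
Conditions: NaI, acetone, reflux, dark
Reagents that add atoms: sodium iodide, [Na+].[I-]
Why: Finkelstein halide exchange under neutral conditions that do not epimerise the α-stereocentre.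

Step 21
Reactants: 32 (3E,6S)-9-iodo-2,6-dimethyl-2-(triethylsilyloxy)non-3-en-5-one; 17 1,4-bis(tert-butyldimethylsilyloxy)-2-[(2E,5S,6E)-7-iodo-3-methyl-5-(triethylsilyloxy)octa-2,6-dien-1-yl]-6-methylbenzene
Product: 34 1,4-bis(tert-butyldimethylsilyloxy)-2-methyl-6-[(2E,5S,6E,11S,13E)-3,7,11,15-tetramethyl-12-oxo-5,15-bis(triethylsilyloxy)hexadeca-2,6,13-trien-1-yl]benzene, via alkylzinc iodide 33 (not isolated)
Conditions: 32, activated Zn dust, LiCl, THF, 35 °C; then 17, Pd(dppf)Cl2 (5 mol %), THF/DMA, rt → 40 °C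
Reagents that add atoms: none
Why: Knochel zinc insertion tolerates the enone, and Pd-catalysed sp³–sp² Negishi cross-coupling forms C7′–C8′ with retention of the vinyl iodide geometry (6′E) without creating or disturbing a stereocentre.

Step 22
Reactants: 34 the bis-TBS bis-TES coupling product
Product: 35 1,4-bis(tert-butyldimethylsilyloxy)-2-[(2E,5S,6E,11S,13E)-5,15-dihydroxy-3,7,11,15-tetramethyl-12-oxohexadeca-2,6,13-trien-1-yl]-6-methylbenzene
Conditions: PPTS, MeOH/CH2Cl2, 0 °C → rt
Reagents that add atoms: none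
Why: Acid-catalysed methanolysis cleaves both alkyl TES ethers while the acid-stable aryl TBS ethers stay in place.

Step 23
Reactants: 35 the 5′,15′-diol
Product: 36 (2E,5S,6E,11S,13E)-1-[2,5-bis(tert-butyldimethylsilyloxy)-3-methylphenyl]-15-hydroxy-3,7,11,15-tetramethyl-12-oxohexadeca-2,6,13-trien-5-yl acetate
Conditions: Ac2O (1.5 equiv), pyridine, DMAP (cat.), CH2Cl2, 0 °C
Reagents that add atoms: acetic anhydride, CC(=O)OC(C)=O
Why: Acylation is selective for the secondary allylic alcohol because the tertiary alcohol is inert under these conditions and the phenols are still silylated.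

Step 24
Reactants: 36 the bis-TBS acetate
Product: 37 (2E,5S,6E,11S,13E)-1-(2,5-dihydroxy-3-methylphenyl)-15-hydroxy-3,7,11,15-tetramethyl-12-oxohexadeca-2,6,13-trien-5-yl acetate (target)
Conditions: TBAF/AcOH (1:1, 2.4 equiv), THF, 0 °C, argon
Reagents that add atoms: none
Why: Buffered fluoride desilylation removes the aryl TBS ethers within minutes and spares the allylic acetate, the enone and the epimerisable C11′ centre.

**Compound list**
1 | o-cresol | Cc1ccccc1O | starting material
2 | 2,4-dibromo-6-methylphenol | Cc1cc(Br)cc(Br)c1O | intermediate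
3 | 2-bromo-6-methyl-1,4-benzoquinone | CC1=CC(=O)C=C(Br)C1=O | intermediate
4 | 2-bromo-6-methylbenzene-1,4-diol | Cc1cc(O)cc(Br)c1O | intermediate
5 | 1-bromo-2,5-bis(tert-butyldimethylsilyloxy)-3-methylbenzene | Cc1cc(O[Si](C)(C)C(C)(C)C)cc(Br)c1O[Si](C)(C)C(C)(C)C | intermediate
6 | but-2-yn-1-ol | CC#CCO | starting material
7 | but-2-ynal | CC#CC=O | intermediate
8 | (S)-hepta-1,5-diyn-4-ol | CC#C[C@@H](O)CC#C | intermediate
9 | (S)-4-(triethylsilyloxy)hepta-1,5-diyne | CC[Si](CC)(CC)O[C@H](C#CC)CC#C | intermediate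
10 | dimethyl[(1E,4S)-2-methyl-4-(triethylsilyloxy)hept-1-en-5-yn-1-yl]alane | C[Al](C)/C=C(\C)C[C@H](O[Si](CC)(CC)CC)C#CC | intermediate
11 | lithium butyl(dimethyl)[(1E,4S)-2-methyl-4-(triethylsilyloxy)hept-1-en-5-yn-1-yl]alanate | [Li+].CCCC[Al-](C)(C)/C=C(\C)C[C@H](O[Si](CC)(CC)CC)C#CC | intermediate
12 | (2E,5S)-3-methyl-5-(triethylsilyloxy)oct-2-en-6-yn-1-ol | OC/C=C(\C)C[C@H](O[Si](CC)(CC)CC)C#CC | intermediate
13 | (2E,5S)-1-bromo-3-methyl-5-(triethylsilyloxy)oct-2-en-6-yne | BrC/C=C(\C)C[C@H](O[Si](CC)(CC)CC)C#CC | intermediate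
14 | [2,5-bis(tert-butyldimethylsilyloxy)-3-methylphenyl]magnesium bromide | Cc1cc(O[Si](C)(C)C(C)(C)C)cc([Mg]Br)c1O[Si](C)(C)C(C)(C)C | intermediate
15 | 1,4-bis(tert-butyldimethylsilyloxy)-2-methyl-6-[(2E,5S)-3-methyl-5-(triethylsilyloxy)oct-2-en-6-yn-1-yl]benzene | CC[Si](CC)(CC)O[C@H](C#CC)C/C(C)=C/Cc1cc(O[Si](C)(C)C(C)(C)C)cc(C)c1O[Si](C)(C)C(C)(C)C | intermediate
16 | alkenylzirconocene chloride from 15 (Zr at C7′, E) | CC[Si](CC)(CC)O[C@H](/C=C(\C)[Zr](Cl)(C1C=CC=C1)C1C=CC=C1)C/C(C)=C/Cc1cc(O[Si](C)(C)C(C)(C)C)cc(C)c1O[Si](C)(C)C(C)(C)C | intermediate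
17 | 1,4-bis(tert-butyldimethylsilyloxy)-2-[(2E,5S,6E)-7-iodo-3-methyl-5-(triethylsilyloxy)octa-2,6-dien-1-yl]-6-methylbenzene | CC[Si](CC)(CC)O[C@H](/C=C(\C)I)C/C(C)=C/Cc1cc(O[Si](C)(C)C(C)(C)C)cc(C)c1O[Si](C)(C)C(C)(C)C | intermediate
18 | 2-methylbut-3-yn-2-ol | CC(C)(O)C#C | starting material
19 | triethyl[(2-methylbut-3-yn-2-yl)oxy]silane | CC[Si](CC)(CC)OC(C)(C)C#C | intermediate
20 | chloro[(E)-3-methyl-3-(triethylsilyloxy)but-1-en-1-yl]zirconocene | CC[Si](CC)(CC)OC(C)(C)/C=C/[Zr](Cl)(C1C=CC=C1)C1C=CC=C1 | intermediate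
21 | (E)-triethyl[(4-iodo-2-methylbut-3-en-2-yl)oxy]silane | CC[Si](CC)(CC)OC(C)(C)/C=C/I | intermediate
22 | methyl (S)-3-hydroxy-2-methylpropanoate (Roche ester) | COC(=O)[C@@H](C)CO | starting material
23 | methyl (R)-3-iodo-2-methylpropanoate | COC(=O)[C@@H](C)CI | intermediate
24 | [(R)-3-methoxy-2-methyl-3-oxopropyl]zinc iodide | COC(=O)[C@@H](C)C[Zn]I | intermediate
25 | methyl (S)-2-methylpent-4-enoate | COC(=O)[C@@H](C)CC=C | intermediate
26 | (S)-N-methoxy-N,2-dimethylpent-4-enamide | CON(C)C(=O)[C@@H](C)CC=C | intermediate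
27 | (S)-5-(9-borabicyclo[3.3.1]nonan-9-yl)-N-methoxy-N,2-dimethylpentanamide | CON(C)C(=O)[C@@H](C)CCCB1C2CCCC1CCC2 | intermediate
28 | (S)-5-hydroxy-N-methoxy-N,2-dimethylpentanamide | CON(C)C(=O)[C@@H](C)CCCO | intermediate
29 | (S)-5-chloro-N-methoxy-N,2-dimethylpentanamide | CON(C)C(=O)[C@@H](C)CCCCl | intermediate
30 | [(E)-3-methyl-3-(triethylsilyloxy)but-1-en-1-yl]lithium | CC[Si](CC)(CC)OC(C)(C)/C=C/[Li] | intermediate
31 | (3E,6S)-9-chloro-2,6-dimethyl-2-(triethylsilyloxy)non-3-en-5-one | CC[Si](CC)(CC)OC(C)(C)/C=C/C(=O)[C@@H](C)CCCCl | intermediate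
32 | (3E,6S)-9-iodo-2,6-dimethyl-2-(triethylsilyloxy)non-3-en-5-one | CC[Si](CC)(CC)OC(C)(C)/C=C/C(=O)[C@@H](C)CCCI | intermediate
33 | [(4S,6E)-4,8-dimethyl-5-oxo-8-(triethylsilyloxy)non-6-en-1-yl]zinc iodide | CC[Si](CC)(CC)OC(C)(C)/C=C/C(=O)[C@@H](C)CCC[Zn]I | intermediate
34 | 1,4-bis(tert-butyldimethylsilyloxy)-2-methyl-6-[(2E,5S,6E,11S,13E)-3,7,11,15-tetramethyl-12-oxo-5,15-bis(triethylsilyloxy)hexadeca-2,6,13-trien-1-yl]benzene | CC[Si](CC)(CC)O[C@H](/C=C(\C)CCC[C@H](C)C(=O)/C=C/C(C)(C)O[Si](CC)(CC)CC)C/C(C)=C/Cc1cc(O[Si](C)(C)C(C)(C)C)cc(C)c1O[Si](C)(C)C(C)(C)C | intermediate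
35 | 1,4-bis(tert-butyldimethylsilyloxy)-2-[(2E,5S,6E,11S,13E)-5,15-dihydroxy-3,7,11,15-tetramethyl-12-oxohexadeca-2,6,13-trien-1-yl]-6-methylbenzene | O[C@H](/C=C(\C)CCC[C@H](C)C(=O)/C=C/C(C)(C)O)C/C(C)=C/Cc1cc(O[Si](C)(C)C(C)(C)C)cc(C)c1O[Si](C)(C)C(C)(C)C | intermediate
36 | (2E,5S,6E,11S,13E)-1-[2,5-bis(tert-butyldimethylsilyloxy)-3-methylphenyl]-15-hydroxy-3,7,11,15-tetramethyl-12-oxohexadeca-2,6,13-trien-5-yl acetate | CC(=O)O[C@H](/C=C(\C)CCC[C@H](C)C(=O)/C=C/C(C)(C)O)C/C(C)=C/Cc1cc(O[Si](C)(C)C(C)(C)C)cc(C)c1O[Si](C)(C)C(C)(C)C | intermediate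
37 | (2E,5S,6E,11S,13E)-1-(2,5-dihydroxy-3-methylphenyl)-15-hydroxy-3,7,11,15-tetramethyl-12-oxohexadeca-2,6,13-trien-5-yl acetate | CC(=O)O[C@H](/C=C(\C)CCC[C@H](C)C(=O)/C=C/C(C)(C)O)C/C(C)=C/Cc1cc(O)cc(C)c1O | target

**Step count**
Total steps: 24.
Longest linear sequence: 11 steps (steps 5–11 then 21–24 from but-2-yn-1-ol; equally steps 14–24 from the Roche ester), which is 46 % of the total.

**Three steps most likely to fail**

Step 6, asymmetric propargylation of the ynal. The small, linear alkynyl group and a fast uncatalysed background reaction can erode the ee, and the sense of induction rests on analogy with aryl aldehydes, so it must be confirmed by Mosher ester analysis. The fallback sets out from but-2-ynal 7 and separates C–C bond formation from stereocontrol. Zinc-mediated Barbier addition of propargyl bromide (THF/aq NH4Cl) gives racemic hepta-1,5-diyn-4-ol F1. Buffered Dess–Martin oxidation gives hepta-1,5-diyn-4-one F2. Noyori asymmetric transfer hydrogenation with RuCl(p-cymene)[(S,S)-TsDPEN] in i-PrOH, for which ynones are privileged substrates, then returns to the route at (S)-hepta-1,5-diyn-4-ol 8.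

Step 8, carboalumination with hydroxymethylation. Trapping the alanate with paraformaldehyde is capricious, and steps 9–10 then still depend on a Grignard allylation. The fallback sets out from aryl bromide 5 and silyl ether 9 and moves C1′ to the arene side. Grignard reagent 14 is formylated with DMF to 2,5-bis(tert-butyldimethylsilyloxy)-3-methylbenzaldehyde F3. DIBAL-H at −78 °C (to avoid aryl-to-benzyl silyl migration) gives [2,5-bis(tert-butyldimethylsilyloxy)-3-methylphenyl]methanol F4, and NCS/PPh3 gives 2,5-bis(tert-butyldimethylsilyloxy)-3-methylbenzyl chloride F5. Alkenylalane 10, made from 9 as in the first stage of step 8, is then coupled directly with F5 under Ni(0) catalysis (NiCl2(PPh3)2/n-BuLi, THF, rt; Negishi–Lipshutz benzylation). This forms C1′–C2′ instead of Ar–C1′ and returns to the route at alkyne 15.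

Step 21, the Negishi union. The δ-zincio enone 33 may cyclise onto its ketone, epimerise C11′ or undergo β-hydride elimination before coupling. The fallback sets out from Weinreb amide 26 and vinyl iodide 17 and postpones enone formation until after the union. The 9-BBN adduct 27 of 26 is coupled with 17 by B-alkyl Suzuki–Miyaura reaction (Pd(dppf)Cl2, AsPh3, Cs2CO3, DMF/THF/H2O, rt) to give (2S,6E,8S,10E)-12-[2,5-bis(tert-butyldimethylsilyloxy)-3-methylphenyl]-N-methoxy-N,2,6,10-tetramethyl-8-(triethylsilyloxy)dodeca-6,10-dienamide F6. Addition of vinyllithium 30 at −78 °C then returns to the route at 34, and steps 17, 18 and 20 are no longer needed.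

**Further compounds**
F1 | step 6 | racemic hepta-1,5-diyn-4-ol | CC#CC(O)CC#C
F2 | step 6 | hepta-1,5-diyn-4-one | CC#CC(=O)CC#C
F3 | step 8 | 2,5-bis(tert-butyldimethylsilyloxy)-3-methylbenzaldehyde | Cc1cc(O[Si](C)(C)C(C)(C)C)cc(C=O)c1O[Si](C)(C)C(C)(C)C
F4 | step 8 | [2,5-bis(tert-butyldimethylsilyloxy)-3-methylphenyl]methanol | Cc1cc(O[Si](C)(C)C(C)(C)C)cc(CO)c1O[Si](C)(C)C(C)(C)C
F5 | step 8 | 2,5-bis(tert-butyldimethylsilyloxy)-3-methylbenzyl chloride | Cc1cc(O[Si](C)(C)C(C)(C)C)cc(CCl)c1O[Si](C)(C)C(C)(C)C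
F6 | step 21 | (2S,6E,8S,10E)-12-[2,5-bis(tert-butyldimethylsilyloxy)-3-methylphenyl]-N-methoxy-N,2,6,10-tetramethyl-8-(triethylsilyloxy)dodeca-6,10-dienamide | CC[Si](CC)(CC)O[C@H](/C=C(\C)CCC[C@H](C)C(=O)N(C)OC)C/C(C)=C/Cc1cc(O[Si](C)(C)C(C)(C)C)cc(C)c1O[Si](C)(C)C(C)(C)C
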